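**Plan**
1. Cuts: the C11–O(aryl) bond last (Mitsunobu reaction with isofraxidin); before that ring A at C1–C2 and C4–C5, which removes C2–C3(=O)–C4Me2 as a five-carbon sulfonyl allene and leaves a ring B cyclohexenol carrying CH2I on C10.
2. Feature used: C3 is a ketone lying between C2 and C4, and C5 is the allylic end of C5=C6–C7 in ring B. A C7–O–C3 enol ether (allyl vinyl ether) can therefore hand C4 to C5 by a [3,3] shift and leave C2 as a sulfonyl-stabilised enolate carbon that alkylates C1.
3. Forward order: ring B by Diels–Alder reaction of a 1-methoxy-3-silyloxypentadiene with citraconic anhydride; adjustment of C1, C7 and C11; ring A in one operation; then alkene shift C6=C7 to C7=C8, desilylation and etherification.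
4. Stereochemistry: C9/C10 (C11 and C1 cis, both anti to the C10 methyl) from the cis dienophile. C7 and the absolute configuration come from a reagent-controlled CBS reduction of the racemic 6-bromo enone with separation of diastereomers. C5 comes from C7 by suprafacial [3,3] transfer, which makes the ring fusion trans.
5. Helpers: the C2 phenylsulfonyl group (carbanion acceleration) and the C6 bromide (face control in the CBS reduction) are removed together with Bu3SnH; the C8 centre disappears when the alkene moves.

Key step: step 11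

Remark: carbons carry drimane numbers throughout (ring A C1–C5 and C10, ring B C5–C10, C11 = CH2O on C9); β is the face of the C10 methyl group, α the opposite face; compounds 5–11 are racemic and are drawn as the enantiomer that is carried on.

**Route**

Step 1
Reactants: 1 (E)-4-methoxybut-3-en-2-one
Product: 2 (E)-1-methoxypent-1-en-3-one
Conditions: LiN(iPr)2, THF, −78 °C; MeI, −78 to −20 °C
Reagents that add atoms: iodomethane, CI
Why: Kinetic deprotonation of the methyl ketone side of the vinylogous ester and C-methylation of the cross-conjugated lithium enolate (enolate alkylation) should give the ethyl ketone.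

Step 2
Reactants: 2 (E)-1-methoxypent-1-en-3-one
Product: 3 (1E,3Z)-3-(tert-butyldimethylsilyloxy)-1-methoxypenta-1,3-diene
Conditions: TBSOTf, Et3N, Et2O, 0 °C
Reagents that add atoms: tert-butyldimethylsilyl trifluoromethanesulfonate, CC(C)(C)[Si](C)(C)OS(=O)(=O)C(F)(F)F
Why: Amine-mediated enolisation and O-silylation (silyl enol ether formation) should give the electron-rich 1-alkoxy-3-silyloxy diene with the (Z)-enol ether expected from these conditions.

Step 3
Reactants: 3 (1E,3Z)-3-(tert-butyldimethylsilyloxy)-1-methoxypenta-1,3-diene, 4 citraconic anhydride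
Product: 5 cis-fused Diels–Alder anhydride
Conditions: toluene, 0 °C to rt
Reagents that add atoms: none
Why: In this Diels–Alder reaction the nucleophilic methyl-bearing diene terminus should bond to the unsubstituted olefinic carbon of the anhydride (C8–C9 and C5–C10 bonds), and suprafacial addition to the cyclic Z-dienophile sets C9–H and C10–CH3 cis, so that C1 and C11 lie together on the α face.

Step 4
Reactants: 5 cis-fused Diels–Alder anhydride
Product: 6 enol ether diol
Conditions: LiAlH4, THF, 0 °C to rt; aqueous NaOH work-up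
Reagents that add atoms: none
Why: Hydride reduction of the cyclic anhydride should give the cis 1,4-diol while the silyl enol ether and the methyl ether are inert.

Step 5
Reactants: 6 enol ether diol
Product: 8 enone alcohol, via bis-silyl ether 7 (not isolated)
Conditions: TBDPSCl, imidazole, CH2Cl2, −20 °C; then 1 M HCl, THF, rt
Reagents that add atoms: tert-butylchlorodiphenylsilane, CC(C)(C)[Si](Cl)(c1ccccc1)c1ccccc1
Why: Silylation is expected to prefer the C11 hydroxyl on the methine carbon over the neopentyl C1 hydroxyl, and acid then hydrolyses the silyl enol ether and eliminates methanol (β-elimination) to the enone, with C8 settling as the more stable epimer (methyl trans to the C9 substituent).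

Step 6
Reactants: 8 enone alcohol
Product: 9 iodo enone
Conditions: PPh3, I2, imidazole, toluene, 70 °C
Reagents that add atoms: iodine, II
Why: Appel-type iodination should convert the neopentyl alcohol into the iodide by SN2 displacement of the alkoxyphosphonium ion, a path without cationic rearrangement.

Step 7
Reactants: 9 iodo enone
Product: 11 bromo enone, via dibromo ketone 10 (not isolated)
Conditions: Br2, CH2Cl2, 0 °C; then Et3N, 0 °C to rt
Reagents that add atoms: bromine, BrBr
Why: Bromine addition to the enone and base-induced loss of HBr (E1cB elimination) should give the 2-bromo enone, whose C6 bromide is the large group needed by the next reduction.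

Step 8
Reactants: 11 bromo enone
Product: 12 bromo allylic alcohol
Conditions: (S)-1-methyl-3,3-diphenyltetrahydro-1H,3H-pyrrolo[1,2-c][1,3,2]oxazaborole (cat.), catecholborane, toluene, −78 °C; chromatography
Reagents that add atoms: none
Why: In this CBS reduction the catalyst, reading the bromovinyl side as the large group, should deliver hydride to the α face of C7 in both enantiomers of 11, so the wanted enantiomer gives the (7R)-7β-alcohol 12 (OH trans to CH2I and CH2OSi) and the other enantiomer gives a separable cis diastereomer, which fixes C7 and the absolute configuration.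

Step 9
Reactants: 13 2-methylbut-3-yn-2-ol
Product: 15 allenyl sulfoxide, via propargyl sulfenate 14 (not isolated)
Conditions: PhSCl, Et3N, CH2Cl2, −78 °C to rt
Reagents that add atoms: benzenesulfenyl chloride, ClSc1ccccc1
Why: O-Sulfenylation followed by [2,3]-sigmatropic rearrangement of the propargyl sulfenate should give the allenyl sulfoxide.

Step 10
Reactants: 15 allenyl sulfoxide
Product: 16 3-methyl-1-(phenylsulfonyl)buta-1,2-diene
Conditions: 3-chloroperbenzoic acid, CH2Cl2, 0 °C
Reagents that add atoms: 3-chloroperbenzoic acid, OOC(=O)c1cccc(Cl)c1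
Why: Sulfoxide-to-sulfone oxidation should be faster than epoxidation of the electron-poor allene.

Step 11
Reactants: 12 bromo allylic alcohol, 16 3-methyl-1-(phenylsulfonyl)buta-1,2-diene
Product: 19 bromo keto sulfone decalin, via sulfonylallyl ether anion 17 (not isolated), via ketosulfone enolate 18 (not isolated)
Conditions: KH (1.1 equiv), THF, 0 °C; 16; then DMSO, rt to 65 °C; aqueous NH4Cl
Reagents that add atoms: none
Why: The potassium alkoxide of 12 adds to the central allene carbon of 16 to give the sulfonyl-stabilised 2-oxyallyl carbanion 17, which undergoes a carbanion-accelerated Claisen ([3,3]) rearrangement through the axial C7–O bond to form C4–C5 and the β-keto sulfone enolate 18, and this enolate then C-alkylates the neopentyl iodide to form C1–C2. The closest known reaction type is the carbanion-accelerated Claisen rearrangement of allyl 2-(arylsulfonyl)vinyl ethers, known to build quaternary carbons next to substituted centres, followed by intramolecular alkylation of a β-keto sulfone anion. Ring A closes in a 6-(enolendo)-exo-tet mode; the sigmatropic step itself closes no ring. C5 is controlled by the C7 carbinol centre through suprafacial 1,3-transfer (C4 arrives on the β face, H5 ends α), and because CH2I sits on the α face of C10 the new ring is trans-fused; C4 is not stereogenic and the C2 centre is removed in step 12. The step needs C- over O-alkylation and no ether formation by the alkoxide: the iodide leaving group and the soft sulfonyl-stabilised carbon favour C-alkylation, and the alkoxide cannot reach C1 because C7–O and CH2I lie on opposite faces of ring B.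

Step 12
Reactants: 19 bromo keto sulfone decalin
Product: 20 C6=C7 decalone silyl ether
Conditions: Bu3SnH, azobisisobutyronitrile (cat.), toluene, 90 °C
Reagents that add atoms: none
Why: Tin hydride radical chain reduction should remove both helper groups, the vinyl bromide by halogen abstraction and the α-sulfonyl ketone by addition–fragmentation (desulfonylation), leaving the C6=C7 alkene and the C3 ketone.

Step 13
Reactants: 20 C6=C7 decalone silyl ether
Product: 21 C7=C8 decalone silyl ether
Conditions: RhCl3·3H2O (cat.), EtOH, 75 °C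
Reagents that add atoms: none
Why: Rhodium hydride addition and β-hydride elimination (alkene isomerisation) should move the double bond to the trisubstituted C7=C8 position, driven by relief of the 1,3-diaxial C8/C10 methyl interaction, while further migration to C8=C9 would need a tertiary alkyl–rhodium species.

Step 14
Reactants: 21 C7=C8 decalone silyl ether
Product: 22 keto alcohol
Conditions: Bu4NF, THF, rt
Reagents that add atoms: none
Why: Fluoride-induced desilylation should free the C11 alcohol without touching the ketone or the alkene.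

Step 15
Reactants: 22 keto alcohol, 23 isofraxidin
Product: 24 target CNP0127079.1
Conditions: PPh3, diisopropyl azodicarboxylate, THF, 0 °C to rt
Reagents that add atoms: none
Why: Mitsunobu etherification should couple the acidic 7-hydroxycoumarin with the primary C11 alcohol at a CH2 carbon, so no stereocentre is touched.

**Compound list**
1 | (E)-4-methoxybut-3-en-2-one | CO/C=C/C(C)=O | starting material
2 | (E)-1-methoxypent-1-en-3-one | CCC(=O)/C=C/OC | intermediate
3 | (1E,3Z)-3-(tert-butyldimethylsilyloxy)-1-methoxypenta-1,3-diene | CO/C=C/C(=C/C)O[Si](C)(C)C(C)(C)C | intermediate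
4 | citraconic anhydride (3-methylfuran-2,5-dione) | CC1=CC(=O)OC1=O | starting material
5 | cis-fused anhydride: ring B cyclohexene with 5-OMe (both epimers), C7=C8 silyl enol ether (7-OTBS, 8-Me), 9β-H, 10β-Me, anhydride carbons C1 and C11 on the α face; racemic | O=C1OC(=O)[C@@]2(C)C(OC)CC(O[Si](C)(C)C(C)(C)C)=C(C)[C@@H]12 | intermediate
6 | diol from 5: 10α-CH2OH and 9α-CH2OH, enol ether and 5-OMe unchanged; racemic | OC[C@@H]1C(C)=C(O[Si](C)(C)C(C)(C)C)CC(OC)[C@]1(C)CO | intermediate
7 | 11-O-tert-butyldiphenylsilyl ether of 6 (C1 hydroxyl free); racemic | CC(C)(C)[Si](c1ccccc1)(c1ccccc1)OC[C@@H]1C(C)=C(O[Si](C)(C)C(C)(C)C)CC(OC)[C@]1(C)CO | intermediate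
8 | ring B enone (C5=C6–C7=O) with 8β-Me, 9α-CH2OTBDPS, 10β-Me, 10α-CH2OH; racemic | CC(C)(C)[Si](c1ccccc1)(c1ccccc1)OC[C@@H]1[C@@H](C)C(=O)C=C[C@]1(C)CO | intermediate
9 | iodide of 8 (10α-CH2I); racemic | CC(C)(C)[Si](c1ccccc1)(c1ccccc1)OC[C@@H]1[C@@H](C)C(=O)C=C[C@]1(C)CI | intermediate
10 | 5,6-dibromo-7-ketone from 9 (C5 and C6 unassigned); racemic | CC(C)(C)[Si](c1ccccc1)(c1ccccc1)OC[C@@H]1[C@@H](C)C(=O)C(Br)C(Br)[C@]1(C)CI | intermediate
11 | 6-bromo enone (C5=C6(Br)–C7=O), other groups as in 9; racemic | CC(C)(C)[Si](c1ccccc1)(c1ccccc1)OC[C@@H]1[C@@H](C)C(=O)C(Br)=C[C@]1(C)CI | intermediate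
12 | (7R)-6-bromo-7β-hydroxy cyclohexene (C5=C6), 8β-Me, 9α-CH2OTBDPS, 10β-Me, 10α-CH2I; single enantiomer | CC(C)(C)[Si](c1ccccc1)(c1ccccc1)OC[C@@H]1[C@@H](C)[C@@H](O)C(Br)=C[C@]1(C)CI | intermediate
13 | 2-methylbut-3-yn-2-ol | CC(C)(O)C#C | starting material
14 | 2-methylbut-3-yn-2-yl benzenesulfenate | CC(C)(OSc1ccccc1)C#C | intermediate
15 | 3-methyl-1-(phenylsulfinyl)buta-1,2-diene (racemic at sulfur) | CC(C)=C=CS(=O)c1ccccc1 | intermediate
16 | 3-methyl-1-(phenylsulfonyl)buta-1,2-diene | CC(C)=C=CS(=O)(=O)c1ccccc1 | intermediate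
17 | potassium salt of the carbanion of the 7β-O-[3-methyl-1-(phenylsulfonyl)but-2-en-2-yl] ether of 12 (C7–O–C3(=C4Me2)–C2H(−)SO2Ph) | CC(C)(C)[Si](c1ccccc1)(c1ccccc1)OC[C@@H]1[C@@H](C)[C@@H](OC(=C(C)C)[CH-]S(=O)(=O)c2ccccc2)C(Br)=C[C@]1(C)CI.[K+] | intermediate
18 | potassium enolate of the β-keto sulfone: ring B with C6(Br)=C7, 5β-C(Me)2–C(=O)–CH(−)SO2Ph, 5α-H | CC(C)(C)[Si](c1ccccc1)(c1ccccc1)OC[C@@H]1[C@@H](C)C=C(Br)[C@@H](C(C)(C)C(=O)[CH-]S(=O)(=O)c2ccccc2)[C@]1(C)CI.[K+] | intermediate
19 | trans-decalin: 3-oxo, 2-(phenylsulfonyl) (C2 epimers), 4,4-dimethyl, 6-bromo-C6=C7, 8β-Me, 9α-CH2OTBDPS, 10β-Me, 5α-H | CC(C)(C)[Si](c1ccccc1)(c1ccccc1)OC[C@@H]1[C@@H](C)C=C(Br)[C@H]2C(C)(C)C(=O)C(S(=O)(=O)c3ccccc3)C[C@]12C | intermediate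
20 | trans-decalin: 3-oxo, 4,4-dimethyl, C6=C7, 8β-Me, 9α-CH2OTBDPS, 10β-Me, 5α-H | CC(C)(C)[Si](c1ccccc1)(c1ccccc1)OC[C@@H]1[C@@H](C)C=C[C@H]2C(C)(C)C(=O)CC[C@]12C | intermediate
21 | trans-decalin: 3-oxo, 4,4,8,10-tetramethyl, C7=C8, 9α-CH2OTBDPS (9β-H), 5α-H | CC(C)(C)[Si](c1ccccc1)(c1ccccc1)OC[C@@H]1C(C)=CC[C@H]2C(C)(C)C(=O)CC[C@]12C | intermediate
22 | (5R,9R,10S)-11-hydroxydrim-7-en-3-one (9β-H, CH2OH α) | OC[C@@H]1C(C)=CC[C@H]2C(C)(C)C(=O)CC[C@]12C | intermediate
23 | isofraxidin (7-hydroxy-6,8-dimethoxy-2H-chromen-2-one) | COc1cc2ccc(=O)oc2c(OC)c1O | starting material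
24 | CNP0127079.1: 6,8-dimethoxy-7-{[(5R,9R,10S)-3-oxodrim-7-en-11-yl]oxy}-2H-chromen-2-one | COc1cc2ccc(=O)oc2c(OC)c1OC[C@@H]1C(C)=CC[C@H]2C(C)(C)C(=O)CC[C@]12C | target

**Count and risks**
Total steps: 15. Longest linear sequence: 13 steps (steps 1–8 and 11–15).

Step 11 (most likely to fail). The enolate may alkylate on oxygen, or the neopentyl displacement may stall because ring closure needs a ring B conformer with axial C8, C9 and C10 substituents. Fallback with separate, known steps: starting from 12, acylation with isobutyryl chloride and pyridine gives the isobutyrate ester F1. Ireland–Claisen rearrangement (LiN(iPr)2, Me3SiCl, THF, −78 to 60 °C, then aqueous acid) carries the same suprafacial C7-to-C5 transfer and gives the acid F2. MeLi (two equivalents) converts it into the methyl ketone F3. KN(SiMe3)2 in THF/DMPU closes ring A by enolate alkylation to the bromo decalone F4. Bu3SnH reduction then returns to the route at 20.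

Step 13. The catalyst may fail to migrate the hindered ring alkene, or migration may run on toward C8=C9 with loss of the C9 centre. Fallback by oxidation and reductive transposition: starting from 20, SeO2 (cat.) with t-BuOOH hydroxylates the allylic C8 methine (ene reaction then [2,3] shift) to the tertiary allylic alcohol F5. Et3SiH with BF3·OEt2 at −78 °C then removes the hydroxyl with allylic transposition (hydride to C6), returning to the route at 21.

Step 8. In the wanted enantiomer the catalyst must override the substrate's preference for β-face attack, so facial selectivity may be poor and separation inefficient. Fallback by substrate-controlled reduction and resolution through esters: starting from 11, Luche reduction (NaBH4, CeCl3·7H2O, MeOH) gives the racemic 7α-alcohol F6. Mitsunobu inversion with (S)-2-methoxy-2-phenylacetic acid gives two diastereomeric 7β-esters, the wanted mandelate ester F7 and the ester of the other enantiomer F8, which are separated. Methanolysis of F7 (K2CO3, MeOH) returns to the route at 12.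

**Further compounds**
F1 | step 11 | isobutyrate ester of 12 | CC(C)(C)[Si](c1ccccc1)(c1ccccc1)OC[C@@H]1[C@@H](C)[C@@H](OC(=O)C(C)C)C(Br)=C[C@]1(C)CI
F2 | step 11 | acid from Ireland–Claisen rearrangement (5β-C(Me)2CO2H, C6(Br)=C7) | CC(C)(C)[Si](c1ccccc1)(c1ccccc1)OC[C@@H]1[C@@H](C)C=C(Br)[C@@H](C(C)(C)C(=O)O)[C@]1(C)CI
F3 | step 11 | methyl ketone (5β-C(Me)2C(=O)CH3) | CC(C)(C)[Si](c1ccccc1)(c1ccccc1)OC[C@@H]1[C@@H](C)C=C(Br)[C@@H](C(C)(C)C(C)=O)[C@]1(C)CI
F4 | step 11 | 6-bromo C6=C7 trans-decalone (19 without the sulfonyl group) | CC(C)(C)[Si](c1ccccc1)(c1ccccc1)OC[C@@H]1[C@@H](C)C=C(Br)[C@H]2C(C)(C)C(=O)CC[C@]12C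
F5 | step 13 | 8α-hydroxy derivative of 20 (tertiary allylic alcohol, C6=C7) | CC(C)(C)[Si](c1ccccc1)(c1ccccc1)OC[C@@H]1[C@](C)(O)C=C[C@H]2C(C)(C)C(=O)CC[C@]12C
F6 | step 8 | 7α-alcohol from 11 (OH cis to CH2I); racemic | CC(C)(C)[Si](c1ccccc1)(c1ccccc1)OC[C@@H]1[C@@H](C)[C@H](O)C(Br)=C[C@]1(C)CI
F7 | step 8 | 7β-(S)-2-methoxy-2-phenylacetate of the wanted enantiomer | CC(C)(C)[Si](c1ccccc1)(c1ccccc1)OC[C@@H]1[C@@H](C)[C@@H](OC(=O)[C@@H](OC)c2ccccc2)C(Br)=C[C@]1(C)CI
F8 | step 8 | (S)-2-methoxy-2-phenylacetate of the other ring enantiomer | CC(C)(C)[Si](c1ccccc1)(c1ccccc1)OC[C@H]1[C@H](C)[C@H](OC(=O)[C@@H](OC)c2ccccc2)C(Br)=C[C@@]1(C)CI
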